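In the early minutes of Sunday's run X rose fast, to 57% of the E charged at 10.0 min, and from 30.0 min on the readings levelled out at an average of 81.3%.

| flask | E | Z | G | remark | time |
|---|---|---|---|---|---|
| Sunday's | 0.50 M | 1.6 equiv (in portions, 3) | 10 mM | run made earlier; portions every 2.5 min |  |
| south | 0.50 M | 1.05 equiv (in portions, 3) | 10.0 mM | the portions of Z follow each other after 2.5 min, the first at the start | 1.5 h |
| north-east | 0.15 M | 1.05 equiv | 10.0 mM | everything together at the start | 1.5 h |

- Sunday's (time / min: X / %): 10.0: 57; 20.0: 75; 30.0: 81; 40.0: 80; 50.0: 83

(each reading ± 1.5 percentage points)

- where the amount of E changes, what is given in equivalents or mol% on it follows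

- the flask that ends with the higher amount of X, in percent of the E charged, or "neither" when 2 percentage points or less lies between them (south / north-east / neither)
- final X, as a percentage of the E charged, in south
- final X, as a percentage of the E charged, in north-east

Was Z the limiting reagent on Sunday? I read it as not, counting one Z per X: 1.6 equiv was charged against a plateau of 81.3%.

So what took the rest? I supposed that G is used up against E, mole for mole, and does not turn over. In north-east c(G) over c(E) is 6.67%. This ratio, the G toll, is then the share of the E charged that G takes away. On Sunday and in south it is 2.00%, which is lower than in north-east.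

How much of the remainder becomes X? Sunday's plateau over what its toll leaves gives 83.0%, my selectivity, which I carried over unchanged. I set aside that south and north-east get less Z than Sunday's 1.6 equiv and that north-east gets its Z all at once. That made 81.3% in south and 77.5% in north-east, so I put south ahead by 3.9 percentage points, beyond the margin of 2 points.

The forecast differed: north-east, with 76% in south and 92% in north-east, on the ground that north-east “is limited by neither G nor Z and nearly completes”.

The flasks gave south: 76.6% in south and 68.7% in north-east.

    E + G → J (k = 9.01 L mol⁻¹ min⁻¹)
    Z + L → X (k = 40.8 L mol⁻¹ min⁻¹)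
    Z + D → Q (k = 39.7 L mol⁻¹ min⁻¹)
    L ⇌ D (K = 0.475, k = 4.74 min⁻¹)
    E ⇌ L (K = 0.0450, k = 0.139 min⁻¹)

At 1.50 h north-east held J at 6.67%, beside a toll of 6.67%. The remaining 93.3% held X at 68.7%, Q at 23.7%, E at 0.905%, L at 0.0304% and D at 0.0135%, so X took 73.6% of it, not my 83.0%. The neighbour flask, north-east with 1.80 equiv of Z, has the same toll and ended with J at 6.67%. There X took 79.4% of the remainder, ending at 74.1%, with Q at 19.2%.

The numbers in the tables are calculated on assumed constants; the scatter is artificial.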